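**Retrosynthetic overview**
- Target ⇒ final one-flask double annulation of an (S,E)-enyne-phenol: prenal diethyl acetal closes the pyran (chromenylation via oxa-6π), then 5-iodo-resacetophenone closes the furan (Sonogashira / 5-endo-dig).
- Enyne-phenol ⇒ (E)-2-methyl-enal (one-carbon Colvin homologation) ⇒ (S)-3-aryl-1-butene + methacrolein (cross-metathesis fixes the E-trisubstituted alkene).
- (S)-3-Aryl-1-butene ⇒ silyl-protected 3-methoxy-4-vinylphenol + ethylene (Ni-catalysed asymmetric hydrovinylation sets the only stereocentre).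
- Vinylarene ⇒ 4-hydroxy-2-methoxybenzaldehyde; iodophenol ⇒ 2,4-dihydroxyacetophenone.
- Ring order: pyran first, furan second, both in the last operation; both benzene rings come from the starting materials.

Assumption: the SMILES is read as (S) at the benzylic carbon and (E) at the trisubstituted alkene. In step 2 the phosphoramidite antipode that gives the (S)-olefin is used; I have not assigned which antipode that is, so it is fixed by chiral HPLC on the first run.

**Step 1**
Reactants: 1 4-hydroxy-2-methoxybenzaldehyde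
Product: 3 tert-butyl(4-ethenyl-3-methoxyphenoxy)dimethylsilane, via potassium 4-ethenyl-3-methoxyphenolate 2 (not isolated)
Conditions: Ph3PCH3Br (2.3 equiv), KOtBu (2.3 equiv), THF, 0 °C → rt; then TBSCl (1.5 equiv), rt
Reagents that add atoms: methyltriphenylphosphonium bromide C[P+](c1ccccc1)(c1ccccc1)c1ccccc1.[Br-]; tert-butyldimethylsilyl chloride CC(C)(C)[Si](C)(C)Cl
Why: Wittig methylenation with excess ylide tolerates the phenoxide, and the potassium phenoxide formed is O-silylated in the same flask by TBSCl; no stereocentre is involved.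

**Step 2**
Reactants: 3 tert-butyl(4-ethenyl-3-methoxyphenoxy)dimethylsilane; 4 ethylene
Product: 5 tert-butyl{4-[(2S)-but-3-en-2-yl]-3-methoxyphenoxy}dimethylsilane
Conditions: [(η3-allyl)NiBr]2 (1 mol%), BINOL/bis(1-phenylethyl)amine phosphoramidite (2 mol%), NaBArF4 (2.5 mol%), ethylene (1 atm), CH2Cl2, −70 °C
Reagents that add atoms: none
Why: Ni-catalysed asymmetric hydrovinylation: cationic Ni–H adds Markovnikov to the vinylarene, ethylene inserts and β-H elimination gives the branched 3-aryl-1-butene, with the chiral phosphoramidite selecting the styrene face so that the (S) centre is set here (alkoxy-substituted vinylarenes are established substrates).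

**Step 3**
Reactants: 5 tert-butyl{4-[(2S)-but-3-en-2-yl]-3-methoxyphenoxy}dimethylsilane; 6 methacrolein (2-methylprop-2-enal)
Product: 7 (2E,4S)-4-{4-[(tert-butyldimethylsilyl)oxy]-2-methoxyphenyl}-2-methylpent-2-enal
Conditions: Hoveyda–Grubbs II (5 mol%), methacrolein (8 equiv), 1,4-benzoquinone (10 mol%), CH2Cl2, 40 °C
Reagents that add atoms: none
Why: Olefin cross-metathesis of the terminal alkene with excess methacrolein gives the thermodynamically favoured (E)-2-methyl-enal; the benzylic stereocentre is not touched and benzoquinone suppresses Ru–H double-bond migration.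

**Step 4**
Reactants: 7 (2E,4S)-4-{4-[(tert-butyldimethylsilyl)oxy]-2-methoxyphenyl}-2-methylpent-2-enal
Product: 9 3-methoxy-4-[(2S,3E)-4-methylhex-3-en-5-yn-2-yl]phenol, via silyl ether enyne 8 (not isolated)
Conditions: TMSCHN2 (1.3 equiv), LDA (1.3 equiv), THF, −78 → 0 °C; then MeOH, K2CO3 (0.3 equiv), rt; aq. NH4Cl work-up
Reagents that add atoms: trimethylsilyldiazomethane C[Si](C)(C)C=[N+]=[N-]
Why: Colvin rearrangement (1,2-addition of lithio-TMS-diazomethane, Peterson elimination, loss of N2, 1,2-H shift of the alkylidene carbene) turns the enal into the terminal enyne at low temperature without touching the γ-stereocentre or the alkene geometry, and the aryl silyl ether is then cleaved by base-catalysed methanolysis.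

**Step 5**
Reactants: 10 1-(2,4-dihydroxyphenyl)ethanone
Product: 11 1-(2,4-dihydroxy-5-iodophenyl)ethanone
Conditions: ICl (1.05 equiv), AcOH, rt; recrystallise
Reagents that add atoms: iodine monochloride ClI
Why: Electrophilic aromatic iodination goes to C5, para to the chelated 2-OH and ortho to the free 4-OH, the less hindered of the two activated positions (minor 3-iodo isomer removed by crystallisation).

**Step 6**
Reactants: 9 3-methoxy-4-[(2S,3E)-4-methylhex-3-en-5-yn-2-yl]phenol; 11 1-(2,4-dihydroxy-5-iodophenyl)ethanone; 12 1,1-diethoxy-3-methylbut-2-ene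
Product: 16 1-{6-hydroxy-2-[(2E,4S)-4-(7-methoxy-2,2-dimethyl-2H-chromen-6-yl)pent-2-en-2-yl]-1-benzofuran-5-yl}ethanone, via o-quinone methide 13 (not isolated), via chromene enyne 14 (not isolated), via alkynylphenol 15 (not isolated)
Conditions: 12 (1.5 equiv), 3-picoline, 135 °C (EtOH distilled off); cool, degas; then 11 (1.05 equiv), PdCl2(PPh3)2 (3 mol%), CuI (6 mol%), Et3N (4 equiv), 70 °C
Reagents that add atoms: none
Why: Two heteroannulations are telescoped: pyridine-base chromenylation of the phenol with the prenal acetal (transacetalisation, ortho C-alkylation, loss of EtOH to the o-quinone methide, oxa-6π electrocyclisation) closes the pyran at the less hindered ortho position, then Sonogashira coupling of the untouched terminal enyne with the o-iodophenol and in situ Cu/Pd-assisted 5-endo-dig cycloisomerisation (Castro–Stephens-type benzofuran synthesis) closes the furan, all under basic conditions that leave the stereocentre and the (E)-alkene intact.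

**Compound list**
1 | 4-hydroxy-2-methoxybenzaldehyde | COc1cc(O)ccc1C=O | starting material
2 | potassium 4-ethenyl-3-methoxyphenolate | COc1cc([O-])ccc1C=C.[K+] | intermediate
3 | tert-butyl(4-ethenyl-3-methoxyphenoxy)dimethylsilane | COc1cc(O[Si](C)(C)C(C)(C)C)ccc1C=C | intermediate
4 | ethylene | C=C | starting material
5 | tert-butyl{4-[(2S)-but-3-en-2-yl]-3-methoxyphenoxy}dimethylsilane | COc1cc(O[Si](C)(C)C(C)(C)C)ccc1[C@@H](C)C=C | intermediate
6 | methacrolein (2-methylprop-2-enal) | CC(=C)C=O | starting material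
7 | (2E,4S)-4-{4-[(tert-butyldimethylsilyl)oxy]-2-methoxyphenyl}-2-methylpent-2-enal | COc1cc(O[Si](C)(C)C(C)(C)C)ccc1[C@@H](C)/C=C(\C)C=O | intermediate
8 | tert-butyl{3-methoxy-4-[(2S,3E)-4-methylhex-3-en-5-yn-2-yl]phenoxy}dimethylsilane | COc1cc(O[Si](C)(C)C(C)(C)C)ccc1[C@@H](C)/C=C(\C)C#C | intermediate
9 | 3-methoxy-4-[(2S,3E)-4-methylhex-3-en-5-yn-2-yl]phenol | COc1cc(O)ccc1[C@@H](C)/C=C(\C)C#C | intermediate
10 | 1-(2,4-dihydroxyphenyl)ethanone | CC(=O)c1ccc(O)cc1O | starting material
11 | 1-(2,4-dihydroxy-5-iodophenyl)ethanone | CC(=O)c1cc(I)c(O)cc1O | intermediate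
12 | 1,1-diethoxy-3-methylbut-2-ene | CCOC(OCC)C=C(C)C | starting material
13 | 3-methoxy-6-(3-methylbut-2-en-1-ylidene)-4-[(2S,3E)-4-methylhex-3-en-5-yn-2-yl]cyclohexa-2,4-dien-1-one (o-quinone methide) | COC1=CC(=O)C(=CC=C(C)C)C=C1[C@@H](C)/C=C(\C)C#C | intermediate
14 | 7-methoxy-2,2-dimethyl-6-[(2S,3E)-4-methylhex-3-en-5-yn-2-yl]-2H-chromene | COc1cc2c(cc1[C@@H](C)/C=C(\C)C#C)C=CC(C)(C)O2 | intermediate
15 | 1-(2,4-dihydroxy-5-{(3E,5S)-5-(7-methoxy-2,2-dimethyl-2H-chromen-6-yl)-3-methylhex-3-en-1-yn-1-yl}phenyl)ethanone | COc1cc2c(cc1[C@@H](C)/C=C(\C)C#Cc1cc(C(C)=O)c(O)cc1O)C=CC(C)(C)O2 | intermediate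
16 | 1-{6-hydroxy-2-[(2E,4S)-4-(7-methoxy-2,2-dimethyl-2H-chromen-6-yl)pent-2-en-2-yl]-1-benzofuran-5-yl}ethanone (CNP0347774.1) | COc1cc2c(cc1[C@@H](C)/C=C(\C)c1cc3cc(C(C)=O)c(O)cc3o1)C=CC(C)(C)O2 | target

**Step count**
Total: 6 steps. Longest linear sequence: 5 steps (1 → 2 → 3 → 4 → 6); step 5 is a one-step side branch.

**Three steps most likely to fail, with fallbacks**

Step 6 (telescoped double annulation). Risks: loss of the terminal enyne during the 135 °C chromenylation, and the competing ortho position between OH and OMe. The fallback changes both the ring order and the pyran-forming chemistry. It sets out from 9 and 11 and runs only the Sonogashira / 5-endo-dig annulation (PdCl2(PPh3)2, CuI, Et3N, DMF, 65 °C) to isolate 1-{6-hydroxy-2-[(2E,4S)-4-(4-hydroxy-2-methoxyphenyl)pent-2-en-2-yl]-1-benzofuran-5-yl}ethanone F1. Its free, non-chelated phenol is O-alkylated with 2-methylbut-3-yn-2-yl trifluoroacetate (DBU, cat. CuCl2, MeCN, 0 °C) to 1-{6-hydroxy-2-[(2E,4S)-4-{2-methoxy-4-[(2-methylbut-3-yn-2-yl)oxy]phenyl}pent-2-en-2-yl]-1-benzofuran-5-yl}ethanone F2. The pyran is then closed by aromatic propargyl Claisen rearrangement / [1,5]-H shift / oxa-6π electrocyclisation (N,N-diethylaniline, 160 °C, or Ph3PAuNTf2 at rt), which comes back to the route at 16.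

Step 3 (cross-metathesis to a trisubstituted enal next to a branched, benzylic allylic carbon). Risks: low conversion and alkene migration. The fallback sets out from 5. Lemieux–Johnson cleavage (cat. OsO4, NaIO4, 2,6-lutidine, dioxane/H2O) gives (2R)-2-{4-[(tert-butyldimethylsilyl)oxy]-2-methoxyphenyl}propanal F3; the spatial arrangement is unchanged and only the CIP descriptor changes. F3 is used crude because it is configurationally labile. Wittig olefination with 2-(triphenylphosphoranylidene)propanal (benzene, 60 °C) gives the (E)-enal and comes back to the route at 7.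

Step 2 (asymmetric hydrovinylation). Risks: ee erosion with the ortho-methoxy group and cationic oligomerisation of the electron-rich styrene. The fallback sets out from 3. CuH-catalysed Markovnikov hydroboration (Cu(OAc)2, DTBM-SEGPHOS antipode, HBpin, THF, rt) gives 2-[(1R)-1-{4-[(tert-butyldimethylsilyl)oxy]-2-methoxyphenyl}ethyl]-4,4,5,5-tetramethyl-1,3,2-dioxaborolane F4. Zweifel olefination (vinylmagnesium bromide, THF; I2, MeOH; NaOMe) transfers the benzylic carbon with retention and comes back to the route at 5.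

**Further compounds**
F1 | step 6 | 1-{6-hydroxy-2-[(2E,4S)-4-(4-hydroxy-2-methoxyphenyl)pent-2-en-2-yl]-1-benzofuran-5-yl}ethanone | COc1cc(O)ccc1[C@@H](C)/C=C(\C)c1cc2cc(C(C)=O)c(O)cc2o1
F2 | step 6 | 1-{6-hydroxy-2-[(2E,4S)-4-{2-methoxy-4-[(2-methylbut-3-yn-2-yl)oxy]phenyl}pent-2-en-2-yl]-1-benzofuran-5-yl}ethanone | COc1cc(OC(C)(C)C#C)ccc1[C@@H](C)/C=C(\C)c1cc2cc(C(C)=O)c(O)cc2o1
F3 | step 3 | (2R)-2-{4-[(tert-butyldimethylsilyl)oxy]-2-methoxyphenyl}propanal | COc1cc(O[Si](C)(C)C(C)(C)C)ccc1[C@@H](C)C=O
F4 | step 2 | 2-[(1R)-1-{4-[(tert-butyldimethylsilyl)oxy]-2-methoxyphenyl}ethyl]-4,4,5,5-tetramethyl-1,3,2-dioxaborolane | COc1cc(O[Si](C)(C)C(C)(C)C)ccc1[C@@H](C)B1OC(C)(C)C(C)(C)O1
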